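The whole route rests on opening the O–C3 bond of the 3(2H)-furanone (ring A: O, C10, C1, C2, C3; germacrane numbering) and folding its oxygen back onto C1. The precursor is therefore a 1,10-oxirane, set by catalytic asymmetric epoxidation, that bears an enyne (C2–C4) at C1. The key step exploits the acidic oxirane C1–H and the inert C10–O bond. Metalation and transfer of one oxygen atom give an oxiranolate that collapses. C1 becomes the ketone, while the oxirane oxygen stays on quaternary C10 and adds to C3. Three ring atoms become five in one operation. A Barbier allylation then builds lactone ring B, and metathesis at C4=C5 closes the carbocycle.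

Key step: step 6

Remark: germacrane numbering (C1–C15) is used for every intermediate, and (R)-2-vinyloxirane is taken to be a commercial compound.

Step 1
Reactants: 1 (R)-2-vinyloxirane; 2 lithium acetylide–ethylenediamine complex
Product: 3 (S)-hex-1-en-5-yn-3-ol
Conditions: DMSO, 0 to 23 °C; then H2O
Reagents that add atoms: none
Why: SN2 epoxide opening, in which the hard acetylide attacks the unsubstituted oxirane carbon in DMSO, so the C–O bond at the stereocenter (the later C8) is not touched and its configuration comes from 1.

Step 2
Reactants: 3 (S)-hex-1-en-5-yn-3-ol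
Product: 5 (3S,5E)-6-iodo-5-methylhexa-1,5-dien-3-ol, via alkenylalane 4 (not isolated)
Conditions: AlMe3 (3 equiv), Cp2ZrCl2 (0.3 equiv), CH2Cl2, 0 to 23 °C; then I2, THF, −30 °C
Reagents that add atoms: trimethylaluminium, C[Al](C)C; iodine, II
Why: Negishi carboalumination adds Me and Al syn across the terminal alkyne with Al at the terminus, and iodinolysis with retention should give the E iodide (Me cis to I), while the monosubstituted alkene reacts far more slowly.

Step 3
Reactants: 5 (3S,5E)-6-iodo-5-methylhexa-1,5-dien-3-ol
Product: 6 tert-butyl{[(3S,5E)-6-iodo-5-methylhexa-1,5-dien-3-yl]oxy}dimethylsilane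
Conditions: TBSCl, imidazole, DMF, 23 °C
Reagents that add atoms: tert-butyldimethylsilyl chloride, CC(C)(C)[Si](C)(C)Cl
Why: Standard silyl ether formation masks the C8 hydroxyl against the oxidant of step 5 and the amide base of step 6 and touches no stereocenter.

Step 4
Reactants: 6 tert-butyl{[(3S,5E)-6-iodo-5-methylhexa-1,5-dien-3-yl]oxy}dimethylsilane; 7 2-methylbut-1-en-3-yne
Product: 8 tert-butyl{[(3S,5E)-5,9-dimethyldeca-1,5,9-trien-7-yn-3-yl]oxy}dimethylsilane
Conditions: PdCl2(PPh3)2 (3 mol%), CuI (6 mol%), Et3N, THF, 23 °C
Reagents that add atoms: none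
Why: Sonogashira coupling of an alkenyl iodide runs at room temperature with retention of the E geometry and brings in C2, C3, C4 and C15 in one piece.

Step 5
Reactants: 8 tert-butyl{[(3S,5E)-5,9-dimethyldeca-1,5,9-trien-7-yn-3-yl]oxy}dimethylsilane
Product: 9 tert-butyldimethyl{[(2S)-1-[(2R,3R)-2-methyl-3-(3-methylbut-3-en-1-yn-1-yl)oxiran-2-yl]but-3-en-2-yl]oxy}silane (the 1R,10R-epoxide)
Conditions: 1,2:4,5-di-O-isopropylidene-β-D-erythro-2,3-hexodiulo-2,6-pyranose (0.3 equiv), Oxone (2KHSO5·KHSO4·K2SO4), K2CO3, Bu4NHSO4, MeCN/CH2(OMe)2/aq. Na2B4O7 buffer, 0 °C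
Reagents that add atoms: potassium peroxymonosulfate (active part of Oxone), [K+].[O-]S(=O)(=O)OO
Why: Shi epoxidation, in which the chiral dioxirane attacks the most electron-rich, trisubstituted enyne alkene through the spiro transition state that gives R,R-epoxides from E-trisubstituted alkenes, so the catalyst sets C10 (R), while the monosubstituted and the 1,1-disubstituted alkene are poorer substrates.

Step 6
Reactants: 9 the 1R,10R-epoxide
Product: 13 (2R)-2-[(2S)-2-(tert-butyldimethylsilyloxy)but-3-en-1-yl]-2-methyl-5-(prop-1-en-2-yl)furan-3(2H)-one, via oxiranyllithium 10 (not isolated), via lithium oxiranolate 11 (not isolated), via hydroxy ynone 12 (not isolated)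
Conditions: lithium 2,2,6,6-tetramethylpiperidide (from the amine and n-BuLi, 1.15 equiv), THF, −78 °C; 2-(phenylsulfonyl)-3-phenyloxaziridine (1.2 equiv), −78 °C; MeOH, −78 to 23 °C; aq. NH4Cl
Reagents that add atoms: 2-(phenylsulfonyl)-3-phenyloxaziridine, O=S(=O)(c1ccccc1)N1OC1c1ccccc1
Why: Proposed new method: the amide base removes the one strongly activated proton, the oxirane C1–H (high s character, propargylic, lithium held by the ring oxygen), oxiranyllithium 10 attacks the oxaziridine oxygen, and oxiranolate 11 collapses at once by cleavage of its C1–O(ring) bond, as the α-oxy epoxide of a Rubottom oxidation does, to the alkoxide of ynone 12, which closes on C3 once methanol is present. The closest known reaction types are the trapping of alkynyl-stabilised oxiranyl anions by electrophiles, the electrophilic hydroxylation of organolithium compounds by N-sulfonyloxaziridines and the base-induced cyclisation of α'-hydroxy ynones to 3(2H)-furanones, and their union into a two-atom ring expansion of an oxirane is new. Ring A closes in the 5-endo-dig mode (oxa-Michael addition of the C10 oxygen to C3, proton to C2). No stereocenter is created, since C1 becomes trigonal and C10 keeps its R configuration because none of its four bonds, the C10–O bond included, is ever broken. The step needs site-selective metalation (a non-nucleophilic amide at −78 °C should neither add to the enyne nor open the oxirane), reaction of the ambident anion at C1 rather than C3 (attack at C3 would leave a strained alkylidene oxirane) and cleavage of C1–O rather than C10–O (only the former expels an alkoxide from the carbon that bears O−).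

Step 7
Reactants: 13 the silylated furanone
Product: 14 (2R)-2-[(2S)-2-hydroxybut-3-en-1-yl]-2-methyl-5-(prop-1-en-2-yl)furan-3(2H)-one
Conditions: HF·pyridine, THF, 0 °C
Reagents that add atoms: none
Why: Fluoride-driven silyl ether cleavage under weakly acidic conditions avoids the base that could add the freed C8 hydroxyl to C3 of the furanone, and no stereocenter is involved.

Step 8
Reactants: 14 the hydroxy furanone; 15 2-(bromomethyl)acrylic acid
Product: 16 (2S)-1-[(2R)-2-methyl-3-oxo-5-(prop-1-en-2-yl)-2,3-dihydrofuran-2-yl]but-3-en-2-yl 2-(bromomethyl)acrylate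
Conditions: DCC, DMAP (5 mol%), CH2Cl2, −20 to 0 °C
Reagents that add atoms: none
Why: Steglich esterification acylates the C8 oxygen with retention, and the low temperature and small amount of DMAP should keep the allylic bromide intact.

Step 9
Reactants: 16 the bromomethylacrylate
Product: 17 (5S)-3-(bromomethyl)-5-{[(2R)-2-methyl-3-oxo-5-(prop-1-en-2-yl)-2,3-dihydrofuran-2-yl]methyl}furan-2(5H)-one
Conditions: second-generation Grubbs catalyst (5 mol%), CH2Cl2 (5 mM), 40 °C
Reagents that add atoms: none
Why: Ring-closing metathesis, in which the catalyst loads on the monosubstituted C7 alkene and should close the five-membered butenolide (ring B) faster than a strained bridged ring with the isopropenyl group, leaving C8 untouched.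

Step 10
Reactants: 17 the bromomethyl butenolide; 18 acrolein
Product: 20 (4S,5S)-4-[(1R)-1-hydroxyprop-2-en-1-yl]-3-methylidene-5-{[(2R)-2-methyl-3-oxo-5-(prop-1-en-2-yl)-2,3-dihydrofuran-2-yl]methyl}dihydrofuran-2(3H)-one (C7, C8 and C10 arranged as in the target, C6 epimeric), via allylzinc bromide 19 (not isolated)
Conditions: Zn dust, acrolein (4 equiv), THF/sat. aq. NH4Cl, 0 to 23 °C
Reagents that add atoms: none
Why: Barbier allylation, in which allylzinc 19 reacts at C7 with allylic transposition through a chair transition state on the butenolide face anti to the C8 side chain (C7 trans to C8) and, because C8 is trans to CH2Zn on the ring alkene, with anti topicity that gives the 6R alcohol, while the hindered vinylogous ester carbonyl C1 should not compete with acrolein.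

Step 11
Reactants: 20 the 6R alcohol; 21 angelic acid, (Z)-2-methylbut-2-enoic acid
Product: 22 (1S)-1-[(2S,3R)-4-methylidene-2-{[(2R)-2-methyl-3-oxo-5-(prop-1-en-2-yl)-2,3-dihydrofuran-2-yl]methyl}-5-oxotetrahydrofuran-3-yl]prop-2-en-1-yl (Z)-2-methylbut-2-enoate
Conditions: PPh3 and DIAD (betaine preformed), toluene, −10 to 0 °C
Reagents that add atoms: none
Why: Mitsunobu esterification, in which the carboxylate displaces the alkoxyphosphonium group at C6 by SN2 with inversion (6R to 6S), and preforming the betaine leaves no free phosphine for the enoate units.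

Step 12
Reactants: 22 the angelate diene
Product: 23 target CNP0293168.1 (6S,7R,8S,10R; 4Z)
Conditions: second-generation Hoveyda–Grubbs catalyst (15 mol%, slow addition), 1,4-benzoquinone (30 mol%), toluene (0.5 mM), 90 °C
Reagents that add atoms: none
Why: Ring-closing metathesis, in which the catalyst loads on the monosubstituted C5 alkene and closes onto the isopropenyl group, the ten-membered carbocycle (nine-membered oxacycle) tolerates only the Z geometry at C4=C5, and closure onto C13 would need a four-membered ring.

Compound list
1 | (R)-2-vinyloxirane | C=C[C@@H]1CO1 | starting material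
2 | lithium acetylide–ethylenediamine complex | [Li]C#C.NCCN | starting material
3 | (S)-hex-1-en-5-yn-3-ol | C=C[C@@H](O)CC#C | intermediate
4 | alkenylalane (O-dimethylaluminium alkoxide, E-alkenyl dimethylalane) | C=C[C@@H](O[Al](C)C)C/C(C)=C/[Al](C)C | intermediate
5 | (3S,5E)-6-iodo-5-methylhexa-1,5-dien-3-ol | C=C[C@@H](O)C/C(C)=C/I | intermediate
6 | TBS ether of 5 | C=C[C@@H](O[Si](C)(C)C(C)(C)C)C/C(C)=C/I | intermediate
7 | 2-methylbut-1-en-3-yne | C=C(C)C#C | starting material
8 | (3S,5E)-dienyne silyl ether | C=C[C@@H](O[Si](C)(C)C(C)(C)C)C/C(C)=C/C#CC(C)=C | intermediate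
9 | (1R,10R)-enynyl epoxide | C=C[C@@H](O[Si](C)(C)C(C)(C)C)C[C@@]1(C)O[C@@H]1C#CC(C)=C | intermediate
10 | oxiranyllithium (Li at C1) | C=C[C@@H](O[Si](C)(C)C(C)(C)C)C[C@@]1(C)OC1([Li])C#CC(C)=C | intermediate
11 | lithium oxiranolate (OLi at C1) | C=C[C@@H](O[Si](C)(C)C(C)(C)C)C[C@@]1(C)OC1(O[Li])C#CC(C)=C | intermediate
12 | (10R)-α'-hydroxy ynone | C=C[C@@H](O[Si](C)(C)C(C)(C)C)C[C@@](C)(O)C(=O)C#CC(C)=C | intermediate
13 | (10R)-furanone silyl ether | C=C[C@@H](O[Si](C)(C)C(C)(C)C)C[C@@]1(C)OC(C(C)=C)=CC1=O | intermediate
14 | (8S,10R)-hydroxy furanone | C=C[C@@H](O)C[C@@]1(C)OC(C(C)=C)=CC1=O | intermediate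
15 | 2-(bromomethyl)acrylic acid | C=C(CBr)C(=O)O | starting material
16 | 2-(bromomethyl)acrylate of 14 | C=C[C@@H](OC(=O)C(=C)CBr)C[C@@]1(C)OC(C(C)=C)=CC1=O | intermediate
17 | (8S,10R)-3-(bromomethyl)butenolide | BrCC1=C[C@H](C[C@@]2(C)OC(C(C)=C)=CC2=O)OC1=O | intermediate
18 | acrolein | C=CC=O | starting material
19 | allylzinc bromide from 17 | Br[Zn]CC1=C[C@H](C[C@@]2(C)OC(C(C)=C)=CC2=O)OC1=O | intermediate
20 | α-methylene lactone, 6R alcohol | C=C1C(=O)O[C@@H](C[C@@]2(C)OC(=CC2=O)C(C)=C)[C@@H]1[C@@H](C=C)O | intermediate
21 | angelic acid | C/C=C(/C)C(=O)O | starting material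
22 | α-methylene lactone, 6S angelate | C=C1C(=O)O[C@@H](C[C@@]2(C)OC(=CC2=O)C(C)=C)[C@@H]1[C@H](C=C)OC(=O)/C(C)=C\C | intermediate
23 | CNP0293168.1 | C=C1C(=O)O[C@H]2C[C@@]3(C)OC(=CC3=O)/C(C)=C\[C@H](OC(=O)/C(C)=C\C)[C@H]12 | target

Total steps: 12. Longest linear sequence: 12 steps (1 to 23).

Steps most likely to fail

1. Step 6. The oxiranyllithium may decay by α-elimination before oxygen is transferred, or the ambident anion may be oxygenated unselectively. The fallback avoids the carbanion and sets out from 9. CsOAc in DMF at 70 °C opens the oxirane by SN2 attack at the less hindered, propargylic C1 and leaves the C10–O bond intact, which gives the (1S,10R)-hydroxy acetate F1. K2CO3 in MeOH frees the (1S,10R)-diol F2. MnO2 oxidises only the secondary propargylic alcohol, so the route is rejoined at 12, which closes to 13 with Et2NH in EtOH. The oxirane oxygen still ends as the oxygen of ring A.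

2. Step 12. Closure may be slower than catalyst decay and intermolecular metathesis, because a strained bridged ring with a trisubstituted alkene has to form next to an acylated carbinol. The fallback sets out from 20 and closes the ring before acylation. The free allylic hydroxyl at C6 should speed up loading and turnover of the second-generation Hoveyda–Grubbs catalyst and give the macrocyclic 6R alcohol F3. A Mitsunobu reaction with 21 then inverts C6 inside the ring, and the route is rejoined at 23.

3. Step 11. The activated allylic alcohol may react by SN2' attack or elimination, and traces of phosphine may isomerise the angelate to the E ester or add to the α-methylene lactone. The fallback needs no inversion and sets out from 17. Bu3SnSnBu3 with Pd2(dba)3 gives the allylstannane F4. Its BF3·OEt2-promoted addition to acrolein at −78 °C goes through an open antiperiplanar transition state with syn topicity, again anti to the C8 side chain, and gives the 6S alcohol F5. Acylation with retention by the mixed anhydride of 21 and 2,4,6-trichlorobenzoyl chloride (Et3N, then DMAP, toluene) rejoins the route at 22.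

Further compounds
F1 | step 6 | (1S,10R)-1-acetoxy-10-hydroxy enyne (silyl ether) | C=C[C@@H](O[Si](C)(C)C(C)(C)C)C[C@@](C)(O)[C@@H](OC(C)=O)C#CC(C)=C
F2 | step 6 | (1S,10R)-1,10-diol (silyl ether) | C=C[C@@H](O[Si](C)(C)C(C)(C)C)C[C@@](C)(O)[C@@H](O)C#CC(C)=C
F3 | step 12 | macrocyclic 6R alcohol (6-epi-deacyl target) | C=C1C(=O)O[C@H]2C[C@@]3(C)OC(=CC3=O)/C(C)=C\[C@@H](O)[C@H]12
F4 | step 11 | 3-(tributylstannylmethyl)butenolide | CCCC[Sn](CCCC)(CCCC)CC1=C[C@H](C[C@@]2(C)OC(C(C)=C)=CC2=O)OC1=O
F5 | step 11 | α-methylene lactone, 6S alcohol | C=C1C(=O)O[C@@H](C[C@@]2(C)OC(=CC2=O)C(C)=C)[C@@H]1[C@H](C=C)O
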